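**Retrosynthetic overview**

1. Endgame: target ⇐ exo-face hydride reduction of a C20 norbornanone ⇐ C13 bromide by invertive bromination of an axial alcohol ⇐ MeMgBr addition to the C16 ketone of a tetracyclic 1,4-diketone.
2. Key disconnection (ring B, formed last): the C18–C19 bond between the two ketone α-carbons ⇐ intramolecular oxidative coupling of two silyl enol ethers, one of which is oxidised to an electrophilic α-carbonyl radical cation (enolonium equivalent).
3. Bis(silyl enol ether) ⇐ anti-selective conjugate methylation (quaternary C11) of a 4-silyloxy enone ⇐ Stork–Danheiser union of a norbornenyl-ethyllithium with (R)-6-silyloxy-3-ethoxycyclohexenone (ring A, carried in as a monocycle).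
4. Norbornene fragment (formed first) ⇐ catalytic enantioselective Diels–Alder reaction of a 2-silyloxycyclopentadiene with 2-isopropylacrolein, then decarbonylation with retention (endo isopropyl).
5. Ring order: norbornane → ring A → ring B.

Atom labels C1–C20 follow the order of the carbon atoms in the target SMILES (C4 = CH bearing isopropyl, C6/C8 = norbornane bridgeheads, C7 = one-carbon bridge, C11 = angular-methyl carbon, C13 = CHBr, C16 = carbinol carbon, C18/C19 = ring-fusion CH, C20 = CHOH).

Assumption: the absolute sense of step 4 (catalyst enantiomer) and of step 7 (esterase) is as drawn; the mirror-image catalyst or a complementary esterase is used if the opposite sense is found.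

**Route**

Step 1
Reactants: 1 3-methylbutanal
Product: 2 3-methyl-2-methylidenebutanal (2-isopropylacrolein)
Conditions: 37% aq. CH2O, pyrrolidine (10 mol%), propionic acid (10 mol%), i-PrOH, 45 °C
Reagents that add atoms: formaldehyde C=O
Why: Organocatalytic α-methylenation (Mannich condensation then amine elimination) of the aldehyde; no stereocentre is formed.

Step 2
Reactants: 3 3-ethoxycyclopent-2-en-1-one
Product: 5 3-(2-chloroethyl)cyclopent-2-en-1-one, via dienone 4 (not isolated)
Conditions: CH2=CHMgBr, THF, 0 °C; then conc. HCl, 0 °C to rt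
Reagents that add atoms: vinylmagnesium bromide C=C[Mg]Br; hydrogen chloride Cl
Why: Stork–Danheiser 1,2-addition and acid transposition give the 3-vinyl enone, whose protonated dienone takes up chloride at the terminal carbon (1,6-conjugate hydrochlorination); no stereocentre is formed.

Step 3
Reactants: 5 3-(2-chloroethyl)cyclopent-2-en-1-one
Product: 6 1-(2-chloroethyl)-3-[tri(propan-2-yl)silyloxy]cyclopenta-1,3-diene
Conditions: LDA, THF, −78 °C; i-Pr3SiOTf; used cold at once
Reagents that add atoms: triisopropylsilyl trifluoromethanesulfonate CC(C)[Si](C(C)C)(C(C)C)OS(=O)(=O)C(F)(F)F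
Why: Kinetic α′-deprotonation and O-silylation give the cross-conjugated 2-silyloxy diene (kinetic enolate trapping), and the low temperature avoids γ-deprotonation with loss of chloride; no stereocentre is formed.

Step 4
Reactants: 6 1-(2-chloroethyl)-3-[tri(propan-2-yl)silyloxy]cyclopenta-1,3-diene; 2 3-methyl-2-methylidenebutanal
Product: 7 1-(2-chloroethyl)-2-(propan-2-yl)-5-[tri(propan-2-yl)silyloxy]bicyclo[2.2.1]hept-5-ene-2-carbaldehyde (formyl exo, isopropyl endo)
Conditions: (S)-3,3-diphenyl-1-(2-methylphenyl)tetrahydro-1H,3H-pyrrolo[1,2-c][1,3,2]oxazaborole and HN(SO2CF3)2 (10 mol% each), CH2Cl2, −78 °C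
Reagents that add atoms: none
Why: Enantioselective Lewis-acid-catalysed Diels–Alder reaction (Corey oxazaborolidinium type): the nucleophilic diene terminus C6 bonds to the CH2 of the enal so that the quaternary carbon C4 sits next to bridgehead C8, the formyl group goes exo as usual for 2-substituted acroleins, and the catalyst-controlled face fixes the bridgeheads C6 and C8.

Step 5
Reactants: 7 Diels–Alder aldehyde
Product: 8 1-(2-chloroethyl)-2-endo-(propan-2-yl)-5-[tri(propan-2-yl)silyloxy]bicyclo[2.2.1]hept-5-ene
Conditions: RhCl(PPh3)3 (1.1 equiv), PhCN, 130 °C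
Reagents that add atoms: none
Why: Tsuji–Wilkinson decarbonylation replaces the exo formyl group by hydrogen with retention, so C4 ends with H exo and isopropyl endo, and no free radical is formed that could close onto the enol-ether double bond.

Step 6
Reactants: 9 3-ethoxycyclohex-2-en-1-one
Product: 10 rac-6-acetoxy-3-ethoxycyclohex-2-en-1-one
Conditions: Mn(OAc)3·2H2O (3 equiv), benzene, reflux
Reagents that add atoms: manganese triacetate CC(=O)[O-].CC(=O)[O-].CC(=O)[O-].[Mn+3]
Why: Manganese triacetate α′-acetoxylation of the enone through its enol radical; the product is racemic.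

Step 7
Reactants: 10 rac-6-acetoxy-3-ethoxycyclohex-2-en-1-one
Product: 11 (R)-3-ethoxy-6-hydroxycyclohex-2-en-1-one
Conditions: pig liver esterase, pH 7 phosphate buffer, rt, to about 50% conversion; separate from unreacted (S)-acetate
Reagents that add atoms: none
Why: Enzymatic kinetic resolution by enantioselective ester hydrolysis delivers the (R)-alcohol, the future C13 stereocentre.

Step 8
Reactants: 11 (R)-3-ethoxy-6-hydroxycyclohex-2-en-1-one
Product: 12 (R)-6-[tert-butyl(dimethyl)silyloxy]-3-ethoxycyclohex-2-en-1-one
Conditions: t-BuMe2SiCl, imidazole, DMF, rt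
Reagents that add atoms: tert-butyldimethylsilyl chloride CC(C)(C)[Si](C)(C)Cl
Why: Standard silyl protection of the secondary alcohol; the stereocentre is untouched.

Step 9
Reactants: 8 chloroethyl norbornene silyl enol ether; 12 (R)-6-[tert-butyl(dimethyl)silyloxy]-3-ethoxycyclohex-2-en-1-one
Product: 15 (4R)-4-silyloxy-3-[2-(norbornenyl)ethyl]cyclohex-2-en-1-one, via organolithium 13 (not isolated), via tertiary allylic alcohol 14 (not isolated)
Conditions: LiDBB, THF, −78 °C; then 12, −78 to 0 °C; then 0.5 M HCl, 0 °C
Reagents that add atoms: none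
Why: Reductive lithiation of the primary chloride, 1,2-addition to the vinylogous ester and acid-induced transposition (Stork–Danheiser) join the two enantiopure fragments without creating a lasting stereocentre, and the triisopropylsilyl enol ether survives the brief dilute-acid work-up.

Step 10
Reactants: 15 tethered 4-silyloxy enone
Product: 16 bis(silyl enol ether) with quaternary C11 (methyl trans to the C13 silyloxy group)
Conditions: Me2CuLi (from MeLi, CuI), Me3SiCl, THF, −78 to −40 °C; Et3N work-up
Reagents that add atoms: lithium dimethylcuprate [Li+].C[Cu-]C; chlorotrimethylsilane C[Si](C)(C)Cl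
Why: Chlorosilane-accelerated Gilman conjugate addition occurs anti to the adjacent silyloxy group, setting the quaternary centre C11, and the enolate is trapped regiospecifically as the C16–C18 silyl enol ether.

Step 11
Reactants: 16 bis(silyl enol ether)
Product: 18 tetracyclic 1,4-diketone, via diketone epimer mixture 17 (not isolated)
Conditions: (NH4)2Ce(NO3)6 (2.2 equiv), NaHCO3, MeCN, −20 °C; then DBU, CH2Cl2, rt
Reagents that add atoms: none
Why: Oxidative coupling of silyl enol ethers: single-electron oxidation turns one enol ether into an electrophilic α-carbonyl radical cation (enolonium equivalent) that is captured 6-exo by the other, joining the two ketone α-carbons C18 and C19 to close ring B; both new centres are α to a ketone and DBU equilibrates them to the trans-fused A/B decalone with ring B exo on the norbornanone (the endo face at C19 is blocked by the endo isopropyl group).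

Step 12
Reactants: 18 tetracyclic 1,4-diketone
Product: 19 C16 tertiary alcohol (C13 silyl ether, C20 ketone)
Conditions: MeMgBr (1.2 equiv), CeCl3, THF, −78 °C
Reagents that add atoms: methylmagnesium bromide C[Mg]Br
Why: Cerium-mediated Grignard 1,2-addition goes to the more electrophilic cyclohexanone rather than the flanked norbornanone, and attack from the equatorial direction, opposite the axial angular methyl, gives the axial C16 hydroxyl cis to that methyl.

Step 13
Reactants: 19 C16 tertiary alcohol
Product: 20 C13,C16-diol with C20 ketone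
Conditions: Bu4NF, THF, 40 °C
Reagents that add atoms: none
Why: Fluoride-mediated desilylation frees the axial C13 alcohol without touching any stereocentre.

Step 14
Reactants: 20 C13,C16-diol with C20 ketone
Product: 21 C13 equatorial bromide (C16 alcohol, C20 ketone)
Conditions: CBr4, PPh3, CH2Cl2, 0 °C to rt
Reagents that add atoms: tetrabromomethane BrC(Br)(Br)Br
Why: Appel reaction: the secondary axial alcohol is activated as its alkoxyphosphonium salt and displaced by bromide with inversion to the equatorial bromide cis to the angular methyl, while the hindered axial tertiary alcohol does not react.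

Step 15
Reactants: 21 C13 equatorial bromide
Product: 22 target CNP0295684.1
Conditions: NaBH4, MeOH, −20 °C
Reagents that add atoms: none
Why: Borohydride reduction of the norbornanone from the less hindered exo face gives the endo C20 alcohol.

**Compound list**

1 | 3-methylbutanal | CC(C)CC=O | starting material
2 | 3-methyl-2-methylidenebutanal | CC(C)C(=C)C=O | intermediate
3 | 3-ethoxycyclopent-2-en-1-one | CCOC1=CC(=O)CC1 | starting material
4 | 3-ethenylcyclopent-2-en-1-one (not isolated) | C=CC1=CC(=O)CC1 | intermediate
5 | 3-(2-chloroethyl)cyclopent-2-en-1-one | ClCCC1=CC(=O)CC1 | intermediate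
6 | 1-(2-chloroethyl)-3-[tri(propan-2-yl)silyloxy]cyclopenta-1,3-diene | ClCCC1=CC(O[Si](C(C)C)(C(C)C)C(C)C)=CC1 | intermediate
7 | 1-(2-chloroethyl)-2-(propan-2-yl)-5-[tri(propan-2-yl)silyloxy]bicyclo[2.2.1]hept-5-ene-2-carbaldehyde, formyl exo, isopropyl endo | CC(C)[C@]1(C=O)C[C@H]2C[C@]1(CCCl)C=C2O[Si](C(C)C)(C(C)C)C(C)C | intermediate
8 | 1-(2-chloroethyl)-2-endo-(propan-2-yl)-5-[tri(propan-2-yl)silyloxy]bicyclo[2.2.1]hept-5-ene | CC(C)[C@@H]1C[C@H]2C[C@]1(CCCl)C=C2O[Si](C(C)C)(C(C)C)C(C)C | intermediate
9 | 3-ethoxycyclohex-2-en-1-one | CCOC1=CC(=O)CCC1 | starting material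
10 | rac-6-acetoxy-3-ethoxycyclohex-2-en-1-one | CCOC1=CC(=O)C(OC(C)=O)CC1 | intermediate
11 | (R)-3-ethoxy-6-hydroxycyclohex-2-en-1-one | CCOC1=CC(=O)[C@H](O)CC1 | intermediate
12 | (R)-6-[tert-butyl(dimethyl)silyloxy]-3-ethoxycyclohex-2-en-1-one | CCOC1=CC(=O)[C@H](O[Si](C)(C)C(C)(C)C)CC1 | intermediate
13 | 2-(norbornenyl)ethyllithium from 8 (not isolated) | CC(C)[C@@H]1C[C@H]2C[C@]1(CC[Li])C=C2O[Si](C(C)C)(C(C)C)C(C)C | intermediate
14 | tertiary allylic alcohol from 1,2-addition of 13 to 12, carbinol centre unassigned (not isolated) | CC(C)[C@@H]1C[C@H]2C[C@]1(CCC1(O)C=C(OCC)CC[C@H]1O[Si](C)(C)C(C)(C)C)C=C2O[Si](C(C)C)(C(C)C)C(C)C | intermediate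
15 | (4R)-4-[tert-butyl(dimethyl)silyloxy]-3-{2-[6-endo-isopropyl-3-(triisopropylsilyloxy)bicyclo[2.2.1]hept-2-en-1-yl]ethyl}cyclohex-2-en-1-one | CC(C)[C@@H]1C[C@H]2C[C@]1(CCC1=CC(=O)CC[C@H]1O[Si](C)(C)C(C)(C)C)C=C2O[Si](C(C)C)(C(C)C)C(C)C | intermediate
16 | bis(silyl enol ether): trimethylsilyl enol ether (C16=C18) of the 3-methyl-3-[2-(norbornenyl)ethyl]-4-silyloxycyclohexanone, methyl trans to the silyloxy group; norbornanone as its triisopropylsilyl enol ether | CC(C)[C@@H]1C[C@H]2C[C@]1(CC[C@@]1(C)C=C(O[Si](C)(C)C)CC[C@H]1O[Si](C)(C)C(C)(C)C)C=C2O[Si](C(C)C)(C(C)C)C(C)C | intermediate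
17 | tetracyclic 1,4-diketone as C18/C19 epimer mixture (not isolated) | CC(C)[C@@H]1C[C@H]2C[C@@]13CC[C@]1(C)[C@H](O[Si](C)(C)C(C)(C)C)CCC(=O)C1C3C2=O | intermediate
18 | tetracyclic 1,4-diketone (C16 and C20 ketones, axial C13 silyl ether, trans-fused rings A/B, ring B exo on the norbornanone) | CC(C)[C@@H]1C[C@H]2C[C@@]13CC[C@]1(C)[C@H](O[Si](C)(C)C(C)(C)C)CCC(=O)[C@H]1[C@@H]3C2=O | intermediate
19 | C16 tertiary alcohol (axial OH, equatorial methyl), C13 silyl ether, C20 ketone | CC(C)[C@@H]1C[C@H]2C[C@@]13CC[C@]1(C)[C@H](O[Si](C)(C)C(C)(C)C)CC[C@@](C)(O)[C@H]1[C@@H]3C2=O | intermediate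
20 | C13 axial alcohol, C16 tertiary alcohol, C20 ketone | CC(C)[C@@H]1C[C@H]2C[C@@]13CC[C@]1(C)[C@H](O)CC[C@@](C)(O)[C@H]1[C@@H]3C2=O | intermediate
21 | C13 equatorial bromide, C16 tertiary alcohol, C20 ketone | CC(C)[C@@H]1C[C@H]2C[C@@]13CC[C@]1(C)[C@@H](Br)CC[C@@](C)(O)[C@H]1[C@@H]3C2=O | intermediate
22 | CNP0295684.1 | CC(C)[C@@H]1C[C@H]2C[C@@]13CC[C@]1(C)[C@@H](Br)CC[C@@](C)(O)[C@H]1[C@@H]3[C@H]2O | target

**Step count and risks**

Total steps: 15. Longest linear sequence: 11 (steps 2–5 and 9–15).

Step 11 (key oxidative coupling) is the most likely to fail. The bond joins two secondary carbons that each sit next to a quaternary centre, so nitrate capture of the radical cation or simple desilylation may win, and the final C18 epimer ratio rests on thermodynamics. The fallback sets out from 16 and returns at 18. N-Bromosuccinimide in THF at −78 °C brominates the more reactive trimethylsilyl enol ether of 16 to give the α-bromo ketone F1, a discrete α-keto electrophile. Visible-light atom-transfer cyclisation (Ru(bpy)3Cl2, blue light, DMF) then sends the derived α-keto radical 6-exo onto the triisopropylsilyl enol ether. Loss of the silyl bromide and DBU equilibration give 18.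

Step 14 (Appel bromination) is the second risk: displacement at a secondary carbon next to a quaternary centre can give elimination or methyl migration instead. The fallback sets out from 20 and returns at 21. Dess–Martin oxidation gives the C13 ketone F2, which can only enolise toward C14. LiHMDS and PhNTf2 convert it into the enol triflate F3. LiBr with catalytic [Cp*Ru(MeCN)3]OTf exchanges triflate for bromide to give the alkenyl bromide F4. Hydrogen-atom-transfer hydrogenation (Mn(dpm)3, PhSiH3, t-BuOOH, i-PrOH) delivers hydrogen axially to the α-bromo radical, giving the equatorial bromide 21.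

Step 5 (decarbonylation of a very hindered quaternary aldehyde) is the third risk: β-hydride elimination to alkenes or no reaction are both possible. The fallback sets out from 7 and returns at 8. Dilute HCl in THF first hydrolyses the silyl enol ether to the keto aldehyde F5. This is needed because a C4 radical next to the enol-ether double bond would close to a nortricyclyl radical. Thiol-catalysed radical-chain decarbonylation (tert-dodecanethiol, 1,1'-azobis(cyclohexanecarbonitrile), PhCl, 130 °C) then gives the chloro ketone F6, with hydrogen delivered from the exo face. LDA and i-Pr3SiOTf re-form the only possible enol ether, 8.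

**Further compounds**

F1 | step 11 | α-bromo ketone (bromine at C18) of 16 with the triisopropylsilyl enol ether retained | CC(C)[C@@H]1C[C@H]2C[C@]1(CC[C@@]1(C)C(Br)C(=O)CC[C@H]1O[Si](C)(C)C(C)(C)C)C=C2O[Si](C(C)C)(C(C)C)C(C)C
F2 | step 14 | C13 ketone of 20 (C16 tertiary alcohol, C20 ketone) | CC(C)[C@@H]1C[C@H]2C[C@@]13CC[C@]1(C)C(=O)CC[C@@](C)(O)[C@H]1[C@@H]3C2=O
F3 | step 14 | C13–C14 enol triflate | CC(C)[C@@H]1C[C@H]2C[C@@]13CC[C@]1(C)C(OS(=O)(=O)C(F)(F)F)=CC[C@@](C)(O)[C@H]1[C@@H]3C2=O
F4 | step 14 | C13–C14 alkenyl bromide | CC(C)[C@@H]1C[C@H]2C[C@@]13CC[C@]1(C)C(Br)=CC[C@@](C)(O)[C@H]1[C@@H]3C2=O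
F5 | step 5 | 1-(2-chloroethyl)-5-oxo-2-(propan-2-yl)bicyclo[2.2.1]heptane-2-carbaldehyde, formyl exo | CC(C)[C@]1(C=O)C[C@H]2C[C@]1(CCCl)CC2=O
F6 | step 5 | 4-(2-chloroethyl)-5-endo-(propan-2-yl)bicyclo[2.2.1]heptan-2-one | CC(C)[C@@H]1C[C@H]2C[C@]1(CCCl)CC2=O
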